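Note for the bench. 5.15 turnovers stood in the south-east run at 5.00 h. I counted turnovers (the turnover number) as target made per precatalyst charged:

turnovers = [target] / [precatalyst charged]

| flask | starting material | precatalyst | added ligand | temperature | remark | time |
|---|---|---|---|---|---|---|
| north-east | 0.050 M | 1 mM | 0.29 mM | 30 °C | run made earlier |  |
| south-east | 0.050 M | 1 mM | 1.2 mM | 60 °C | run made earlier |  |
| south-west | 0.050 M | 1.5 mM | 0.58 mM | 30 °C | run made earlier |  |
| blue | 0.050 M | 1.0 mM | 0.58 mM | 60 °C |  | 8.0 h |
| grey | 0.050 M | 1.0 mM | 0.58 mM | 35 °C |  | 8.0 h |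
| red | 0.050 M | 1.0 mM | 0.58 mM | 85 °C |  | 8.0 h |

| run | time / h | target / % |
|---|---|---|
| north-east | 2.00 | 0 |
| north-east | 3.00 | 1.3 |
| north-east | 4.00 | 0.3 |
| north-east | 8.00 | 0 |
| north-east | 12.0 | 0.1 |
| north-east | 20.0 | 2.7 |
| south-east | 0.333 | 0.6 |
| south-east | 1.00 | 2.6 |
| south-east | 1.50 | 0 |
| south-east | 2.50 | 2.4 |
| south-east | 4.00 | 7.1 |
| south-east | 5.00 | 10.3 |
| south-west | 2.00 | 0 |
| south-west | 6.00 | 0 |
| south-west | 8.00 | 1.3 |
| south-west | 12.0 | 0 |
| south-west | 20.0 | 0.6 |

(readings scatter by 1 percentage point)



- the flask that comes out highest in amount of target, in percent of the starting material charged, or "all alike" when all lie within 1.5 percentage points (blue / grey / red / all alike)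
- target at the end, in percent of the starting material charged, blue
- target at the end, in percent of the starting material charged, grey
- target at the end, in percent of the starting material charged, red

Each new flask started with its charges of starting material, precatalyst and added ligand. The south-east count was still climbing, at 1.58 h⁻¹ between 2.50 h and 5.00 h, as read through the scatter. Blue had its temperature and precatalyst but less added ligand. No run tested the ligand by itself, so I kept that rate for blue:

turnovers in blue at 8.0 h = 5.15 + 1.58 h⁻¹ × 3.00 h = 9.89

[target] in blue = 9.89 × 1.0 mM / 0.050 M = 19.8%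

At 30 °C the north-east run read 1.35 turnovers after 20.0 h, so I put grey near 1.08%. No run stood above 60 °C, so I had no count for red. I said to keep the precatalyst charge as written, so that the count could be read against the south-east run: at a given count, target follows the charge in proportion.

The forecast named red highest, with blue 11%, grey 0.5% and red 35%, adding “though catalyst death at 85 °C with little ligand is a risk”. My blue stood above its figure.

The flask that came out highest was blue: blue gave 17.0%, grey 0.211% and red 8.37%.

    starting material → intermediate (k = 0.239 h⁻¹, Ea = 101 kJ mol⁻¹)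
    free catalyst + intermediate → free catalyst + target (k = 133 M⁻¹ h⁻¹, Ea = 53.0 kJ mol⁻¹)
    precatalyst → free catalyst (k = 0.0448 h⁻¹, Ea = 112 kJ mol⁻¹)
    free catalyst → spent catalyst (k = 0.198 h⁻¹, Ea = 90.0 kJ mol⁻¹)
    free catalyst + added ligand ⇌ idle complex, settled at all times (K = 1.50 × 10⁵ M⁻¹, ΔH = −45.0 kJ mol⁻¹)
    (constants at 35 °C)

Blue's target came to 8.52 turnovers and red's to 4.19, about half of blue's. Red's target already stood at 8.37% at 4.00 h, with spent catalyst at >99.9%. A neighbour of blue was charged 4.00 mM of precatalyst, 4.00 times blue's charge. Blue's count carried over gave 68.2% of target. That neighbour gave 56.1%, which is 7.01 turnovers.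

The runs are simulated with constants of no real substance; noise was put on by code.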